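The plan rests on disconnecting the benzofuran-3(2H)-one at O1–C7a and C3–C3a. Its dihydroxybenzo ring (ring A) is tied to the spiro carbon only through the ether oxygen O1 and the ketone carbon C3, which sit on adjacent aromatic carbons, the pattern an aryne acquires from an alkoxide that carries an ester. In one operation a 3,5-dioxygenated benzyne takes up the tertiary alkoxide at oxygen, and the aryl anion closes the five-membered ketone on the methyl ester. The precursor is a 3-hydroxy-2-aryl-2,3-dihydrobenzofuran-3-carboxylate fused to protected (+)-afzelechin at C7–C8, its carbinol centre already set; the aryl phenol is an allyl ether, inert to fluoride.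

Key step: step 14

Abbreviations: MOM = methoxymethyl; PTTL = N-phthaloyl-tert-leucinate; HMDS = hexamethyldisilazane. Chromane locants (O1, C2 to C8a) are used for the afzelechin part; the two centres of the new dihydrofuran ring are called the CH(aryl) centre and the carbinol (later spiro) centre.

Assumption: the sense of induction of Rh2(PTTL)4 is taken from simple 2-(benzyloxy)aryl diazoacetates, for which the R-configured catalyst should give the CH(aryl) centre drawn in 19; if this substrate responds in the opposite sense, Rh2(S-PTTL)4 is used instead, all else unchanged.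

**Aryne precursor**

Step 1
Reactants: 1 phloroglucinol
Product: 2 3,5-bis(methoxymethoxy)phenol
Conditions: MOMCl (2.1 equiv), iPr2NEt, DMF, 0 °C → rt
Reagents that add atoms: chloromethyl methyl ether, COCCl
Why: Williamson-type O-alkylation of the phenoxide with a hard chloromethyl ether should give the bis-ether as the main component of a statistical mixture, from which the mono- and tris-ethers are separated and recycled.

Step 2
Reactants: 2 3,5-bis(methoxymethoxy)phenol
Product: 3 2-bromo-3,5-bis(methoxymethoxy)phenol
Conditions: NBS (1.0 equiv), iPr2NH (10 mol %), CH2Cl2, −78 → 0 °C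
Reagents that add atoms: N-bromosuccinimide, O=C1CCC(=O)N1Br
Why: Amine-mediated ortho-bromination of a phenol, an electrophilic aromatic substitution in which the N-bromoamine hydrogen-bonded to the hydroxyl delivers bromine to C2 (C2 and C6 are equivalent) in preference to C4 between the two acetal groups.

Step 3
Reactants: 3 2-bromo-3,5-bis(methoxymethoxy)phenol
Product: 6 3,5-bis(methoxymethoxy)-2-(trimethylsilyl)phenyl trifluoromethanesulfonate, via aryl trimethylsilyl ether 4 (not isolated), via lithium 2-silylphenoxide 5 (not isolated)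
Conditions: HMDS, THF, 65 °C, then evaporation; n-BuLi, THF, −100 → −78 °C; Tf2O, −78 °C → rt
Reagents that add atoms: hexamethyldisilazane, C[Si](C)(C)N[Si](C)(C)C; trifluoromethanesulfonic anhydride, O=S(=O)(OS(=O)(=O)C(F)(F)F)C(F)(F)F
Why: O-silylation, bromine–lithium exchange and anionic 1,3-shift of silicon from oxygen to carbon (retro-Brook rearrangement) should give the 2-silylphenoxide, which is triflated at oxygen, the standard entry to ortho-silylaryl triflates.

**Benzylating agent**

Step 4
Reactants: 7 4-hydroxybenzyl alcohol
Product: 8 4-(allyloxy)benzyl alcohol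
Conditions: allyl bromide, K2CO3, acetone, reflux
Reagents that add atoms: allyl bromide, C=CCBr
Why: Williamson ether synthesis, selective for the phenol because K2CO3 deprotonates only the more acidic phenolic hydroxyl.

Step 5
Reactants: 8 4-(allyloxy)benzyl alcohol
Product: 9 4-(allyloxy)benzyl chloride
Conditions: SOCl2, CH2Cl2, 0 °C
Reagents that add atoms: thionyl chloride, O=S(Cl)Cl
Why: Chlorodehydroxylation of an electron-rich benzylic alcohol through its chlorosulfite, to which the allyl aryl ether is inert.

**Main line**

Step 6
Reactants: 10 (+)-afzelechin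
Product: 11 (2R,3S)-3,5,7-tris(methoxymethoxy)-2-[4-(methoxymethoxy)phenyl]chromane
Conditions: MOMCl (excess), iPr2NEt, DMF, 0 → 45 °C
Reagents that add atoms: chloromethyl methyl ether, COCCl
Why: Methoxymethylation of the three phenols and, on warming with excess reagent, of the secondary alcohol under an amine base too mild to open the chromane ring, so C2 and C3 are untouched.

Step 7
Reactants: 11 tetrakis-MOM afzelechin
Product: 12 (2R,3S)-8-bromo-3,5,7-tris(methoxymethoxy)-2-[4-(methoxymethoxy)phenyl]chromane
Conditions: NBS (1.0 equiv), CH2Cl2, −78 → −20 °C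
Reagents that add atoms: N-bromosuccinimide, O=C1CCC(=O)N1Br
Why: Electrophilic aromatic bromination of the trioxygenated benzo ring of the chromane at C8, the position between O1 and the 7-ether, which in per-O-alkylated flavan-3-ols reacts in preference to the more crowded C6.

Step 8
Reactants: 12 8-bromochromane
Product: 14 methyl 2-oxo-2-{(2R,3S)-3,5,7-tris(methoxymethoxy)-2-[4-(methoxymethoxy)phenyl]chroman-8-yl}acetate, via 8-lithiochromane 13 (not isolated)
Conditions: n-BuLi, THF, −78 °C; then added to dimethyl oxalate (3 equiv), THF, −78 °C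
Reagents that add atoms: dimethyl oxalate, COC(=O)C(=O)OC
Why: Bromine–lithium exchange and acylation of the aryllithium with excess dialkyl oxalate should stop at the α-keto ester, because the tetrahedral intermediate persists at −78 °C and the ketone formed is flanked by two ortho substituents.

Step 9
Reactants: 14 8-(methoxyoxalyl)chromane
Product: 15 methyl 2-{(2R,3S)-7-hydroxy-3,5-bis(methoxymethoxy)-2-[4-(methoxymethoxy)phenyl]chroman-8-yl}-2-oxoacetate
Conditions: MgBr2·OEt2, Et2O/CH2Cl2, 0 °C → rt
Reagents that add atoms: none
Why: Chelation-assisted cleavage of an aryl ether ortho to a carbonyl group, in which magnesium bridges the keto oxygen and the 7-acetal, the only MOM ether with a carbonyl neighbour, and bromide opens that acetal to leave a hydrogen-bonded phenol.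

Step 10
Reactants: 15 7-hydroxy keto ester; 9 4-(allyloxy)benzyl chloride
Product: 16 methyl 2-{(2R,3S)-7-{[4-(allyloxy)benzyl]oxy}-3,5-bis(methoxymethoxy)-2-[4-(methoxymethoxy)phenyl]chroman-8-yl}-2-oxoacetate
Conditions: K2CO3, NaI (cat.), DMF, 50 °C
Reagents that add atoms: none
Why: Williamson etherification of the phenoxide with a benzylic chloride activated by iodide exchange (Finkelstein catalysis).

Step 11
Reactants: 16 7-O-benzyl keto ester
Product: 18 methyl 2-diazo-2-{(2R,3S)-7-{[4-(allyloxy)benzyl]oxy}-3,5-bis(methoxymethoxy)-2-[4-(methoxymethoxy)phenyl]chroman-8-yl}acetate, via tosylhydrazone 17 (not isolated)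
Conditions: TsNHNH2, MeOH, 60 °C; then DBU, CH2Cl2, rt
Reagents that add atoms: 4-methylbenzenesulfonohydrazide, Cc1ccc(S(=O)(=O)NN)cc1
Why: Condensation of the ketone carbonyl of the α-keto ester with tosylhydrazide and base-induced loss of sulfinate (Bamford–Stevens type) is the standard route from aryl glyoxylates to aryl diazoacetates.

Step 12
Reactants: 18 aryl diazoacetate
Product: 19 cis-configured methyl 2-[4-(allyloxy)phenyl]-2,3-dihydrofuran-3-carboxylate fused through O to C7 and through C to C8 of the protected chromane (CH(aryl) centre S, CH(CO2Me) centre R, chromane 2R,3S)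
Conditions: Rh2(R-PTTL)4 (2 mol %), toluene, −60 °C → rt, slow addition of 18
Reagents that add atoms: none
Why: Intramolecular 1,5 C–H insertion of a donor/acceptor rhodium carbenoid into the benzylic C–H of the 7-O-benzyl ether is known to give cis-2-aryl-2,3-dihydrobenzofuran-3-carboxylates with Rh2(PTTL)4, the chiral carboxylate ligands fixing the CH(aryl) centre, while the ester-bearing centre is erased in step 13 and the chromane C2–H could only be reached through a bridged ring.

Step 13
Reactants: 19 cis ester
Product: 21 methyl 3-hydroxy-2-[4-(allyloxy)phenyl]-2,3-dihydrofuran-3-carboxylate fused to the protected chromane, hydroxyl trans to the aryl group (CH(aryl) centre R, carbinol centre S), via potassium ester enolate 20 (not isolated)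
Conditions: KN(SiMe3)2, THF, −78 °C; then 2-(benzenesulfonyl)-3-phenyloxaziridine, −78 °C
Reagents that add atoms: 2-(benzenesulfonyl)-3-phenyloxaziridine, O=S(=O)(c1ccccc1)N1OC1c1ccccc1
Why: Davis oxidation of an ester enolate, in which the oxaziridine approaches the planar enolate on the face opposite the neighbouring aryl group, so the quaternary centre is set by substrate control with hydroxyl trans to aryl, while loss of the ring aryloxide is stereoelectronically disfavoured (reverse 5-endo-trig).

Step 14
Reactants: 21 tertiary hydroxy ester; 6 3,5-bis(methoxymethoxy)-2-(trimethylsilyl)phenyl trifluoromethanesulfonate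
Product: 24 protected spiro ketone, allyl ether (spiro centre S, CH(aryl) centre R, aryl trans to the benzofuranone ether oxygen), via sodium alkoxide 22 (not isolated), via 3,5-bis(methoxymethoxy)benzyne 23 (not isolated)
Conditions: NaH, THF, 0 °C; then 6 (2.5 equiv, slow addition), CsF, 18-crown-6, THF, rt → 45 °C
Reagents that add atoms: none
Why: Proposed new method: NaH turns the tertiary alcohol into alkoxide 22, fluoride removes the silyl group of 6 with loss of triflate to give aryne 23, the alkoxide oxygen adds to the aryne carbon remote from the flanking methoxymethoxy group, and the aryl anion left next to that group attacks the methyl ester and expels methoxide. The closest known reactions are aryne annulations of oxygen or nitrogen nucleophiles that carry a carbonyl acceptor, such as xanthone formation from salicylate esters, and the acyl-alkylation of arynes by β-keto esters; a tertiary α-hydroxy ester has not been shown in this role. The single ring formed, the five-membered ketone ring of the benzofuranone, closes by 5-exo-trig attack of the aryl anion on the ester carbonyl after intermolecular O-arylation. No stereocentre is created, because only the O–H bond of the carbinol reacts, so the quaternary carbon becomes the spiro centre with its configuration intact and the CH(aryl) centre is not touched. The regioselectivity needed, oxygen at the remote aryne carbon so that the ketone ends next to the 4-oxygen substituent, is secured by the inductive and distortion effect of the 3-alkoxy group; the chemoselectivity needed, acyl capture ahead of protonation of the aryl anion, is secured by the proton-free alkoxide without α-hydrogen, by THF in place of acetonitrile and by the ester held one bond away. The allyl ether is inert to fluoride, so no phenoxide is set free to compete for the aryne.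

Step 15
Reactants: 24 protected spiro ketone, allyl ether
Product: 26 protected spiro ketone with free 4-hydroxyphenyl group and inverted CH(aryl) centre (spiro S, CH(aryl) S, aryl cis to the benzofuranone ether oxygen), via allyl-free phenol 25 (not isolated)
Conditions: Pd(PPh3)4 (5 mol %), K2CO3, MeOH/THF, rt, then 45 °C until the epimer composition is constant
Reagents that add atoms: none
Why: Tsuji–Trost deallylation (allyl transfer to methoxide through π-allylpalladium) frees the phenol, whose phenoxide opens the benzylic C–O bond to a para-quinone methide (retro-oxa-Michael) and recloses 5-exo-trig, so the CH(aryl) centre should settle under thermodynamic control with the aryl group beside the ether oxygen and away from the carbonyl, while chromane C2 cannot follow because its aryl group is still an acetal.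

Step 16
Reactants: 26 CH-epimerised phenol
Product: 27 target spiro-biflavonoid (spiro S, CH(aryl) S, chromane 2R,3S)
Conditions: HCl (3 M in MeOH), 0 → 40 °C
Reagents that add atoms: none
Why: Acid-catalysed acetal methanolysis should remove the four aryl and the one alkyl MOM ether without risk to a stereocentre, since the CH(aryl) centre is already in its thermodynamic configuration and flavan-3-ols tolerate dilute methanolic HCl.

**Compound list**

1 | phloroglucinol (benzene-1,3,5-triol) | Oc1cc(O)cc(O)c1 | starting material
2 | 3,5-bis(methoxymethoxy)phenol | COCOc1cc(O)cc(OCOC)c1 | intermediate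
3 | 2-bromo-3,5-bis(methoxymethoxy)phenol | Oc1cc(OCOC)cc(OCOC)c1Br | intermediate
4 | [2-bromo-3,5-bis(methoxymethoxy)phenoxy]trimethylsilane | C[Si](C)(C)Oc1cc(OCOC)cc(OCOC)c1Br | intermediate
5 | lithium 3,5-bis(methoxymethoxy)-2-(trimethylsilyl)phenoxide | [Li+].[O-]c1cc(OCOC)cc(OCOC)c1[Si](C)(C)C | intermediate
6 | 3,5-bis(methoxymethoxy)-2-(trimethylsilyl)phenyl trifluoromethanesulfonate | COCOc1cc(OCOC)c([Si](C)(C)C)c(OS(=O)(=O)C(F)(F)F)c1 | intermediate
7 | 4-hydroxybenzyl alcohol | OCc1ccc(O)cc1 | starting material
8 | 4-(allyloxy)benzyl alcohol | C=CCOc1ccc(CO)cc1 | intermediate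
9 | 4-(allyloxy)benzyl chloride | C=CCOc1ccc(CCl)cc1 | intermediate
10 | (+)-afzelechin, (2R,3S)-2-(4-hydroxyphenyl)chromane-3,5,7-triol | Oc1cc(O)c2c(c1)O[C@H](c1ccc(O)cc1)[C@@H](O)C2 | starting material
11 | (2R,3S)-3,5,7-tris(methoxymethoxy)-2-[4-(methoxymethoxy)phenyl]chromane | COCOc1cc(OCOC)c2c(c1)O[C@H](c1ccc(OCOC)cc1)[C@@H](OCOC)C2 | intermediate
12 | (2R,3S)-8-bromo-3,5,7-tris(methoxymethoxy)-2-[4-(methoxymethoxy)phenyl]chromane | COCOc1cc(OCOC)c2c(c1Br)O[C@H](c1ccc(OCOC)cc1)[C@@H](OCOC)C2 | intermediate
13 | 8-lithio derivative of 11 | COCOc1cc(OCOC)c2c(c1[Li])O[C@H](c1ccc(OCOC)cc1)[C@@H](OCOC)C2 | intermediate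
14 | methyl 2-oxo-2-{(2R,3S)-3,5,7-tris(methoxymethoxy)-2-[4-(methoxymethoxy)phenyl]chroman-8-yl}acetate | COC(=O)C(=O)c1c(OCOC)cc(OCOC)c2c1O[C@H](c1ccc(OCOC)cc1)[C@@H](OCOC)C2 | intermediate
15 | methyl 2-{(2R,3S)-7-hydroxy-3,5-bis(methoxymethoxy)-2-[4-(methoxymethoxy)phenyl]chroman-8-yl}-2-oxoacetate | COC(=O)C(=O)c1c(O)cc(OCOC)c2c1O[C@H](c1ccc(OCOC)cc1)[C@@H](OCOC)C2 | intermediate
16 | methyl 2-{(2R,3S)-7-{[4-(allyloxy)benzyl]oxy}-3,5-bis(methoxymethoxy)-2-[4-(methoxymethoxy)phenyl]chroman-8-yl}-2-oxoacetate | COC(=O)C(=O)c1c(OCc3ccc(OCC=C)cc3)cc(OCOC)c2c1O[C@H](c1ccc(OCOC)cc1)[C@@H](OCOC)C2 | intermediate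
17 | N-tosylhydrazone of 16 | COC(=O)C(=NNS(=O)(=O)c3ccc(C)cc3)c1c(OCc3ccc(OCC=C)cc3)cc(OCOC)c2c1O[C@H](c1ccc(OCOC)cc1)[C@@H](OCOC)C2 | intermediate
18 | methyl 2-diazo-2-{(2R,3S)-7-{[4-(allyloxy)benzyl]oxy}-3,5-bis(methoxymethoxy)-2-[4-(methoxymethoxy)phenyl]chroman-8-yl}acetate | COC(=O)C(=[N+]=[N-])c1c(OCc3ccc(OCC=C)cc3)cc(OCOC)c2c1O[C@H](c1ccc(OCOC)cc1)[C@@H](OCOC)C2 | intermediate
19 | cis methyl 2-[4-(allyloxy)phenyl]-2,3-dihydrofuran-3-carboxylate fused at C7(O)–C8(C) of the protected chromane; CH(aryl) S, CH(CO2Me) R, chromane 2R,3S | COC(=O)[C@@H]1c2c(cc(OCOC)c3c2O[C@H](c2ccc(OCOC)cc2)[C@@H](OCOC)C3)O[C@@H]1c1ccc(OCC=C)cc1 | intermediate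
20 | potassium ester enolate of 19 | [K+].COC([O-])=C1c2c(cc(OCOC)c3c2O[C@H](c2ccc(OCOC)cc2)[C@@H](OCOC)C3)O[C@@H]1c1ccc(OCC=C)cc1 | intermediate
21 | tertiary hydroxy ester, hydroxyl trans to aryl; CH(aryl) R, carbinol S, chromane 2R,3S | COC(=O)[C@]1(O)c2c(cc(OCOC)c3c2O[C@H](c2ccc(OCOC)cc2)[C@@H](OCOC)C3)O[C@@H]1c1ccc(OCC=C)cc1 | intermediate
22 | sodium alkoxide of 21 | [Na+].COC(=O)[C@]1([O-])c2c(cc(OCOC)c3c2O[C@H](c2ccc(OCOC)cc2)[C@@H](OCOC)C3)O[C@@H]1c1ccc(OCC=C)cc1 | intermediate
23 | 3,5-bis(methoxymethoxy)benzyne | COCOC1=CC(OCOC)=CC#C1 | intermediate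
24 | protected spiro ketone, allyl ether; spiro S, CH(aryl) R, chromane 2R,3S | O=C1c2c(OCOC)cc(OCOC)cc2O[C@]12c1c(cc(OCOC)c3c1O[C@H](c1ccc(OCOC)cc1)[C@@H](OCOC)C3)O[C@@H]2c1ccc(OCC=C)cc1 | intermediate
25 | phenol from 24, configuration unchanged; spiro S, CH(aryl) R | O=C1c2c(OCOC)cc(OCOC)cc2O[C@]12c1c(cc(OCOC)c3c1O[C@H](c1ccc(OCOC)cc1)[C@@H](OCOC)C3)O[C@@H]2c1ccc(O)cc1 | intermediate
26 | CH-epimerised phenol; spiro S, CH(aryl) S, chromane 2R,3S | O=C1c2c(OCOC)cc(OCOC)cc2O[C@]12c1c(cc(OCOC)c3c1O[C@H](c1ccc(OCOC)cc1)[C@@H](OCOC)C3)O[C@H]2c1ccc(O)cc1 | intermediate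
27 | CNP0228515.1; spiro S, CH(aryl) S, chromane 2R,3S | O=C1c2c(O)cc(O)cc2O[C@]12c1c(cc(O)c3c1O[C@H](c1ccc(O)cc1)[C@@H](O)C3)O[C@H]2c1ccc(O)cc1 | target

Total step count: 16. Longest linear sequence: 11 steps (steps 6 to 16, from (+)-afzelechin).

**Steps most likely to fail**

Step 14. The hindered tertiary alkoxide may add to the aryne too slowly, so that the aryne is lost to self-reaction, or the aryl anion may be protonated before it reaches the ester, which would stop at an open aryl ether. The fallback uses known reactions and forms the two bonds in the reverse order. It sets out from 21, converted into its sodium alkoxide 22 with NaH in THF. 2-Fluoro-4,6-bis(methoxymethoxy)phenyllithium F1, made from the corresponding aryl bromide and n-BuLi at −78 °C and kept cold so that LiF is not lost, is added to the methyl ester. The doubly ortho-substituted ketone formed should resist a second addition and give the hydroxy ketone F2. K2CO3 in DMF at 60 °C should then close the ring by intramolecular nucleophilic aromatic substitution, the tertiary alkoxide displacing the fluoride ortho to the ketone; both acetal oxygens are meta to fluorine and do not deactivate that carbon. The configuration is untouched and the route is rejoined at 24.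

Step 15. Opening to the quinone methide may be too slow under mild base, the equilibrium may not lie far enough on the side of the wanted epimer, or methanol may capture the quinone methide. The fallback moves the equilibration to the hydroxy ester, where the aryl group chooses between a small hydroxyl and an ester. It sets out from 21: Pd(PPh3)4 and K2CO3 in MeOH give the phenol F3, which is warmed with the same base until the epimer with aryl cis to hydroxyl, the CH-epimeric phenol F4, prevails. Allyl bromide and K2CO3 in acetone re-protect the phenol only, giving the allyl ether F5. The aryne annulation of step 14 should then give the spiro ketone allyl ether F6 directly with the target CH configuration. Pd(PPh3)4 with morpholine in THF, without carbonate so that the centre is not re-equilibrated, removes the allyl group and the route is rejoined at 26.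

Step 9. Selectivity among the four MOM ethers may be lost, or the Lewis acid may open the chromane C2–O1 bond. The fallback replaces selective deprotection by selective protection. It sets out from 14: dilute HCl in MeOH at rt removes the three aryl MOM ethers, which cleave ahead of the secondary alkyl one, to give the triphenol keto ester F7. MOMCl (2.1 equiv) and iPr2NEt in CH2Cl2 at 0 °C then protect the 5- and 4'-phenols, while the 7-hydroxyl, locked in a hydrogen bond to the ortho keto group, stays free. The route is rejoined at 15.

Further compounds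
F1 | step 14 | 2-fluoro-4,6-bis(methoxymethoxy)phenyllithium | [Li]c1c(F)cc(OCOC)cc1OCOC
F2 | step 14 | hydroxy ketone from 21, 2-fluoro-4,6-bis(methoxymethoxy)benzoyl in place of the ester; CH(aryl) R, carbinol S | O=C(c1c(F)cc(OCOC)cc1OCOC)[C@]1(O)c2c(cc(OCOC)c3c2O[C@H](c2ccc(OCOC)cc2)[C@@H](OCOC)C3)O[C@@H]1c1ccc(OCC=C)cc1
F3 | step 15 | phenol from 21, configuration unchanged | COC(=O)[C@]1(O)c2c(cc(OCOC)c3c2O[C@H](c2ccc(OCOC)cc2)[C@@H](OCOC)C3)O[C@@H]1c1ccc(O)cc1
F4 | step 15 | CH-epimeric phenol, aryl cis to hydroxyl; CH(aryl) S, carbinol S | COC(=O)[C@]1(O)c2c(cc(OCOC)c3c2O[C@H](c2ccc(OCOC)cc2)[C@@H](OCOC)C3)O[C@H]1c1ccc(O)cc1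
F5 | step 15 | allyl ether of F4 | COC(=O)[C@]1(O)c2c(cc(OCOC)c3c2O[C@H](c2ccc(OCOC)cc2)[C@@H](OCOC)C3)O[C@H]1c1ccc(OCC=C)cc1
F6 | step 15 | spiro ketone allyl ether with target CH configuration; spiro S, CH(aryl) S | O=C1c2c(OCOC)cc(OCOC)cc2O[C@]12c1c(cc(OCOC)c3c1O[C@H](c1ccc(OCOC)cc1)[C@@H](OCOC)C3)O[C@H]2c1ccc(OCC=C)cc1
F7 | step 9 | methyl 2-{(2R,3S)-5,7-dihydroxy-2-(4-hydroxyphenyl)-3-(methoxymethoxy)chroman-8-yl}-2-oxoacetate | COC(=O)C(=O)c1c(O)cc(O)c2c1O[C@H](c1ccc(O)cc1)[C@@H](OCOC)C2
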